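Assumption: atom labels follow germacrane numbering (C1/C10 = oxirane carbons, C14 = CHO, C15 = methyl on C4, C6/C8 = acetoxy carbons, C7 = isopropyl carbon). The SMILES then reads as (1R,6R,7S,8R,10S), 4E, with C2 and C9 cis on the oxirane. Compounds 1, 5, 8 and F1 are taken as commercial. The route is a paper design and has not been run.

## Retrosynthetic overview

1. The epoxy-aldehyde comes from Sharpless epoxidation and oxidation of a ring allylic alcohol (C1=C10–C14H2OH), so the oxirane is formed last.
2. The ten-membered ring is formed first, by RCM at C1=C10 (ring-cis trisubstituted olefin) on an acyclic triene that already carries C6, C7, C8 and both acetates.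
3. C6 is set by Evans–Saksena 1,3-anti reduction of a β-hydroxy enone; the C5–C6 bond comes from an (E)-alkenyllithium adding to a Weinreb amide.
4. C7 and C8 are set by an Evans syn-aldol of N-isovaleryl oxazolidinone with a β,γ-unsaturated aldehyde carrying C9, C10 and C14.
5. The building blocks are 2-bromoallyl alcohol, ethylene oxide, the isovaleryl imide and hex-5-en-1-yne.

## Route

**Step 1**
Reactants: 1, 2-bromoprop-2-en-1-ol
Product: 2, 2-bromoallyl 4-methoxybenzyl ether
Conditions: NaH, PMBCl, cat. Bu4NI, THF, 0 °C to rt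
Reagents that add atoms: 4-methoxybenzyl chloride, COc1ccc(CCl)cc1
Why: Williamson etherification; the PMB ether survives the organolithium, boron, aluminium, hydride and Ru steps and is later removed oxidatively without touching acetates.

**Step 2**
Reactants: 2
Product: 3, 3-{[(4-methoxybenzyl)oxy]methyl}but-3-en-1-ol
Conditions: t-BuLi (2.1 equiv), Et2O, −78 °C; then ethylene oxide, BF3·OEt2, −78 °C
Reagents that add atoms: oxirane, C1CO1
Why: Br/Li exchange gives the 2-lithioallyl ether, and BF3-assisted epoxide opening adds C8 and C9.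

**Step 3**
Reactants: 3
Product: 4, 3-{[(4-methoxybenzyl)oxy]methyl}but-3-enal
Conditions: Dess–Martin periodinane, NaHCO3, CH2Cl2, 0 °C; used crude at once
Reagents that add atoms: none
Why: Buffered, base-free Dess–Martin oxidation gives the β,γ-unsaturated aldehyde without moving the olefin into conjugation.

**Step 4**
Reactants: 5, (S)-4-benzyl-3-(3-methylbutanoyl)oxazolidin-2-one; 4
Product: 6, (S)-4-benzyl-3-[(2S,3R)-3-hydroxy-5-{[(4-methoxybenzyl)oxy]methyl}-2-(propan-2-yl)hex-5-enoyl]oxazolidin-2-one
Conditions: Bu2BOTf, i-Pr2NEt, CH2Cl2, 0 to −78 °C; add 4, −78 to 0 °C; pH 7 buffer, MeOH, H2O2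
Reagents that add atoms: none
Why: Evans syn-aldol through the Z-boron enolate and a Zimmerman–Traxler chair; the (S)-benzyl auxiliary sets C7 and C8 syn with the absolute configuration of the target.

**Step 5**
Reactants: 6
Product: 7, (2S,3R)-3-hydroxy-N-methoxy-5-{[(4-methoxybenzyl)oxy]methyl}-N-methyl-2-(propan-2-yl)hex-5-enamide
Conditions: MeNHOMe·HCl, AlMe3, CH2Cl2, −20 to 0 °C
Reagents that add atoms: N,O-dimethylhydroxylamine hydrochloride, CNOC.Cl
Why: Aluminium-amide transamidation, assisted by the free β-hydroxyl, gives the Weinreb amide without epimerising C7.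

**Step 6**
Reactants: 8, hex-5-en-1-yne
Product: 9, (E)-1-iodo-2-methylhexa-1,5-diene
Conditions: AlMe3 (2.5 equiv), Cp2ZrCl2 (0.25 equiv), CH2Cl2, 0 °C to rt; then I2, THF, −30 to 0 °C
Reagents that add atoms: trimethylaluminium, C[Al](C)C; iodine, II
Why: Negishi Zr-catalysed syn-carboalumination of the terminal alkyne (the alkene is inert) and iodinolysis with retention fix the E geometry of C4=C5.

**Step 7**
Reactants: 7; 9
Product: 10, (4R,5S,7E)-4-hydroxy-2-{[(4-methoxybenzyl)oxy]methyl}-8-methyl-5-(propan-2-yl)dodeca-1,7,11-trien-6-one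
Conditions: 9 (2.6 equiv), t-BuLi (5.2 equiv), Et2O, −78 °C; then 7, −78 to −20 °C; aq NH4Cl
Reagents that add atoms: none
Why: I/Li exchange with retention, then Weinreb ketone synthesis; the first equivalent deprotonates the hydroxyl and the chelated tetrahedral intermediate prevents over-addition.

**Step 8**
Reactants: 10
Product: 11, (4R,5S,6R,7E)-2-{[(4-methoxybenzyl)oxy]methyl}-8-methyl-5-(propan-2-yl)dodeca-1,7,11-triene-4,6-diol
Conditions: Me4NBH(OAc)3, MeCN/AcOH 1:1, −30 °C
Reagents that add atoms: none
Why: Evans–Saksena reduction; hydride is delivered intramolecularly from the C8 alkoxyborohydride through a chair, giving the 1,3-anti diol by 1,2-reduction and setting C6 as R.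

**Step 9**
Reactants: 11
Product: 12, the 4,6-diacetate of 11
Conditions: Ac2O, pyridine, DMAP, CH2Cl2, rt
Reagents that add atoms: acetic anhydride, CC(=O)OC(C)=O
Why: DMAP-catalysed acylation of both hindered secondary alcohols installs the two acetates of the target.

**Step 10**
Reactants: 12
Product: 13, (1R,2S,3R,4E,8E)-9-{[(4-methoxybenzyl)oxy]methyl}-5-methyl-2-(propan-2-yl)cyclodeca-4,8-diene-1,3-diyl diacetate (the new C1=C10 olefin is ring-cis, C2 cis to C9)
Conditions: Grubbs II (15 mol %, in portions), toluene, 1 mM, 80 °C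
Reagents that add atoms: none
Why: Ring-closing metathesis; Ru loads on the monosubstituted C1 olefin and closes onto the 1,1-disubstituted olefin, the ten-membered ring favours the cis ring olefin, and the trisubstituted C4=C5 olefin cannot compete because it could only give a cyclobutene.

**Step 11**
Reactants: 13
Product: 14, (1R,2S,3R,4E,8E)-9-(hydroxymethyl)-5-methyl-2-(propan-2-yl)cyclodeca-4,8-diene-1,3-diyl diacetate
Conditions: DDQ (1.2 equiv), CH2Cl2/pH 7 buffer 10:1, 0 °C
Reagents that add atoms: none
Why: Oxidative PMB cleavage is neutral, so the acetates, the allylic acetate and both olefins are untouched.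

**Step 12**
Reactants: 14
Product: 15, (1R,6R,7S,8R,10R)-1,10-epoxy-14-hydroxygermacr-4(E)-ene-6,8-diyl diacetate
Conditions: Ti(Oi-Pr)4, D-(−)-diisopropyl tartrate, t-BuOOH, 4 Å MS, CH2Cl2, −20 °C
Reagents that add atoms: tert-butyl hydroperoxide, CC(C)(C)OO
Why: Sharpless asymmetric epoxidation under reagent control; D-(−)-tartrate gives the (R,R) epoxy alcohol from this E-2,3-disubstituted allylic alcohol (L-(+) gives S,S), and only the olefin bearing the free CH2OH reacts.

**Step 13**
Reactants: 15
Product: 16, (1R,6R,7S,8R,10S)-1,10-epoxy-14-oxogermacr-4(E)-ene-6,8-diyl diacetate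
Conditions: Dess–Martin periodinane, NaHCO3, CH2Cl2, 0 °C to rt
Reagents that add atoms: none
Why: Mild oxidation of the primary epoxy alcohol to the epoxy aldehyde; C10 is quaternary so nothing can epimerise (its descriptor changes from R to S only through CIP priorities).

## Compound list

1 | 2-bromoprop-2-en-1-ol | OCC(Br)=C | starting material
2 | 2-bromoallyl 4-methoxybenzyl ether | C=C(Br)COCc1ccc(OC)cc1 | intermediate
3 | 3-{[(4-methoxybenzyl)oxy]methyl}but-3-en-1-ol | OCCC(=C)COCc1ccc(OC)cc1 | intermediate
4 | 3-{[(4-methoxybenzyl)oxy]methyl}but-3-enal | O=CCC(=C)COCc1ccc(OC)cc1 | intermediate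
5 | (S)-4-benzyl-3-(3-methylbutanoyl)oxazolidin-2-one | CC(C)CC(=O)N1[C@@H](Cc2ccccc2)COC1=O | starting material
6 | syn-aldol imide (2S,3R) | O=C(N1[C@@H](Cc2ccccc2)COC1=O)[C@@H](C(C)C)[C@H](O)CC(=C)COCc1ccc(OC)cc1 | intermediate
7 | Weinreb amide (2S,3R) | CON(C)C(=O)[C@@H](C(C)C)[C@H](O)CC(=C)COCc1ccc(OC)cc1 | intermediate
8 | hex-5-en-1-yne | C#CCCC=C | starting material
9 | (E)-1-iodo-2-methylhexa-1,5-diene | I/C=C(\C)CCC=C | intermediate
10 | β-hydroxy enone (4R,5S,7E) | C=CCC/C(C)=C/C(=O)[C@@H](C(C)C)[C@H](O)CC(=C)COCc1ccc(OC)cc1 | intermediate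
11 | 1,3-anti diol (4R,5S,6R,7E) | C=CCC/C(C)=C/[C@@H](O)[C@@H](C(C)C)[C@H](O)CC(=C)COCc1ccc(OC)cc1 | intermediate
12 | diacetate of 11 | C=CCC/C(C)=C/[C@@H](OC(C)=O)[C@@H](C(C)C)[C@H](OC(C)=O)CC(=C)COCc1ccc(OC)cc1 | intermediate
13 | cyclodecadiene PMB ether (RCM product) | CC(=O)O[C@@H]1/C=C(\C)CC/C=C(/COCc2ccc(OC)cc2)C[C@@H](OC(C)=O)[C@@H]1C(C)C | intermediate
14 | cyclodecadiene allylic alcohol | CC(=O)O[C@@H]1/C=C(\C)CC/C=C(/CO)C[C@@H](OC(C)=O)[C@@H]1C(C)C | intermediate
15 | epoxy alcohol (1R,10R) | CC(=O)O[C@@H]1/C=C(\C)CC[C@H]2O[C@@]2(CO)C[C@@H](OC(C)=O)[C@@H]1C(C)C | intermediate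
16 | (1R,6R,7S,8R,10S)-1,10-epoxy-14-oxogermacr-4(E)-ene-6,8-diyl diacetate | CC(=O)O[C@@H]1/C=C(\C)CC[C@H]2O[C@@]2(C=O)C[C@@H](OC(C)=O)[C@@H]1C(C)C | target
F1 | 4-benzyl-3-(3-methylbutanoyl)oxazolidin-2-one (one enantiomer, for the step 4 fallback; the SMILES omits the configuration of its stereocentre) | CC(C)CC(=O)N1C(Cc2ccccc2)COC1=O | starting material

## Totals and risks

Total steps: 13. Longest linear sequence: 12 (1 → 16 through steps 1–5 and 7–13; step 6 is the one-step side branch).

Three steps most likely to fail: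

1. **Step 10, RCM to a ten-membered ring with a trisubstituted olefin** (oligomerisation or no closure). Fallback: close the ring at C5–C6 instead by intramolecular Nozaki–Hiyama–Kishi addition of an (E)-vinyl iodide to a C6 aldehyde. The C1=C10 olefin would be built beforehand by an intermolecular E-selective HWE, and C6 corrected afterwards by oxidation to the enone and hydroxyl-directed anti reduction.
2. **Step 4, aldol with β,γ-unsaturated aldehyde 4** (isomerisation to the conjugated enal, low yield). Fallback: reverse the bond order. Run a MgCl2-catalysed Evans anti-aldol of imide F1 (of the enantiomeric series that gives the target's configuration) with (E)-3-methylhepta-2,6-dienal to set C6/C7, silylate, and reduce to the C8 aldehyde. Then form C8–C9 by BF3-mediated Sakurai addition of 2-(trimethylsilylmethyl)allyl acetate, where Felkin and 1,3-anti induction reinforce; aldehyde 4 is then never needed.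
3. **Step 12, Sharpless epoxidation of a hindered medium-ring allylic alcohol** (slow or mismatched with the ring's facial bias). Fallback: oxidise 14 to the enal with MnO2 and use nucleophilic epoxidation (t-BuOOH/DBU, or H2O2 with a chiral amine catalyst), which gives the epoxy-aldehyde directly. Alternatively, in the NHK variant, epoxidise the acyclic E-allylic alcohol before ring closure, using tartrate of the handedness that delivers the drawn oxirane configuration.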